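Readings and results were generated by integration with constants of no real substance; scatter was added.

I began at the late end of the cedar flask's run, where between 2.00 min and 2.50 min Z climbed while E fell, and I divided the one change by the other so that time dropped out.

the same everywhere: D 0.014 M

|  | G | X | remark | time |
|---|---|---|---|---|
| cedar | 7 mM | 0.028 M | the very flask that is asked about, followed so far |  |
| flask | 7.00 mM | 0.0280 M |  | 15 min |

cedar run (percent of the D charged)

| time / min | Z / % | E / % |
|---|---|---|
| 0.200 | 0.1 | 6.5 |
| 0.500 | 0.6 | 15.3 |
| 1.00 | 3.3 | 23.5 |
| 1.33 | 4.8 | 26.8 |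
| 2.00 | 10.9 | 27.2 |
| 2.50 | 17.1 | 25.8 |

(standard deviation of a reading: 0.3 percentage points)

- the numbers in the tables scatter by 0.3 percentage points (one standard deviation)

- share of Z in Z plus E at 6.0 s
- share of Z in Z plus E at 15 min
- which of Z and E there is more of at 15 min

Z gained over E gained, which I called the exchange (at the start, a selectivity factor), read 0.0392 from the start to 0.500 min; the first Z reading, 0.1%, carried a scatter of 0.3 percentage points, so I took this later one. Held back to 6.0 s, my exchange gave Z a share of 3.77%. The first reading put E's start at 0.325 min⁻¹ of the charge, and its highest reading was 27.2% at 2.00 min. Past that knee the exchange turned negative, reading −4.43. Running the last two rates forward, I put the crossing of Z and E at 3.07 min. Then I assumed that the whole charge of D ended as Z and E, and this late exchange gave Z a share of 90.9% at 15 min, with Z ahead.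

The forecast, reasoning that “E should be nearly all converted to Z”, gave 0.7% at 6.0 s and 99% at 15 min, with Z ahead.

The flask gave 4.02% and 86.1%, with Z ahead and the crossing at 3.14 min; at 15 min it also held 18.2% as L, which my sum had not counted.

    D → J (k = 0.00712 s⁻¹)
    G + J ⇌ E (K = 3420 M⁻¹, k = 113 M⁻¹ s⁻¹)
    X + J → Z (k = 1.04 M⁻¹ s⁻¹)
    E ⇌ L (K = 1.40, k = 0.00650 s⁻¹)

In this scheme the two forward rates from J stand as X to G, each times its constant, so with X held I scaled the start exchange inversely with G. The neighbour flask had 0.400 of the cedar flask's G, which made my exchange 0.0980 and Z's share 8.93% at 6.0 s. That neighbour flask gave 9.60%, and at 15 min it held 88.5% as Z.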